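The ring is opened at the diaryl ether bond between the central oxygen of pyrogallol ring B and C3 of ring A. Ring A bears O, O and the chain in a 1,3,5 array, which maps onto a symmetric 5-alkylcyclohexane-1,3-dione used as its 3-chloroenone; the ring B oxygen lies para to the benzylic carbon, so keeping that carbon a ketone acidifies the phenol. In one operation the phenoxide displaces chloride by addition–elimination, forming the O–C bond and the 22-membered ring. The precursor is a seco chloroenone phenol: both termini joined by the C14 keto chain. Aromatization of ring A, ether cleavage and a final asymmetric transfer hydrogenation complete gravicycle.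

Key step: step 10

Remark: 16, 17 and 18 are racemic at C5 of the six-membered ring A precursor (their only stereocentre, lost in step 12); the aryl silyl ether of 11 is assumed to fall to methoxide in the first stage of step 8 (if it lasts longer, hydroxide in the second stage gives the same product).

Step 1
Reactants: 1 ω-pentadecalactone
Product: 2 15-hydroxy-N-methoxy-N-methylpentadecanamide
Conditions: MeNHOMe·HCl, AlMe3, CH2Cl2, 0 °C → rt; then 1 M aq. HCl
Reagents that add atoms: N,O-dimethylhydroxylamine hydrochloride, CNOC.Cl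
Why: Weinreb aminolysis by the aluminium amide opens the lactone at the acyl carbon, giving the N-methoxy-N-methyl amide and freeing the terminal primary alcohol.

Step 2
Reactants: 2 15-hydroxy-N-methoxy-N-methylpentadecanamide
Product: 3 15-[(tert-butyldimethylsilyl)oxy]-N-methoxy-N-methylpentadecanamide
Conditions: TBSCl, imidazole, CH2Cl2, rt
Reagents that add atoms: tert-butyldimethylsilyl chloride, CC(C)(C)[Si](C)(C)Cl
Why: Imidazole-promoted silylation of the primary alcohol removes the acidic O–H that would quench the aryllithium of step 4.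

Step 3
Reactants: 4 4-bromo-2,6-dimethoxyphenol
Product: 5 (4-bromo-2,6-dimethoxyphenoxy)triisopropylsilane
Conditions: TIPSCl, imidazole, DMF, 40 °C
Reagents that add atoms: triisopropylsilyl chloride, CC(C)[Si](Cl)(C(C)C)C(C)C
Why: The aryl TIPS ether masks the phenol for bromine–lithium exchange, resists the mild acid of step 5 and is later cleaved by methoxide to a harmless silanol, so no aldehyde (as from an acetal-type group) is released beside the aldehyde-sensitive 1,3-dione.

Step 4
Reactants: 5 (4-bromo-2,6-dimethoxyphenoxy)triisopropylsilane; 3 15-[(tert-butyldimethylsilyl)oxy]-N-methoxy-N-methylpentadecanamide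
Product: 7 15-[(tert-butyldimethylsilyl)oxy]-1-[3,5-dimethoxy-4-(triisopropylsilyloxy)phenyl]pentadecan-1-one, via aryllithium 6 (not isolated)
Conditions: n-BuLi, THF, −78 °C; then 3, −78 → 0 °C; then H2O
Reagents that add atoms: none
Why: Bromine–lithium exchange gives the aryllithium, which adds only once to the Weinreb amide because the chelated tetrahedral adduct persists until aqueous work-up (Weinreb ketone synthesis).

Step 5
Reactants: 7 15-[(tert-butyldimethylsilyl)oxy]-1-[3,5-dimethoxy-4-(triisopropylsilyloxy)phenyl]pentadecan-1-one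
Product: 8 1-[3,5-dimethoxy-4-(triisopropylsilyloxy)phenyl]-15-hydroxypentadecan-1-one
Conditions: CSA (cat.), MeOH/CH2Cl2, 0 °C → rt
Reagents that add atoms: none
Why: Acid-catalysed methanolysis cleaves a primary alkyl TBS ether far faster than a hindered, electron-poor aryl TIPS ether, so only the chain terminus should be unmasked.

Step 6
Reactants: 8 1-[3,5-dimethoxy-4-(triisopropylsilyloxy)phenyl]-15-hydroxypentadecan-1-one
Product: 9 15-[3,5-dimethoxy-4-(triisopropylsilyloxy)phenyl]-15-oxopentadecanal
Conditions: Dess–Martin periodinane, CH2Cl2, rt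
Reagents that add atoms: none
Why: Dess–Martin oxidation stops at the aldehyde under nearly neutral conditions and leaves the aryl ketone and the aryl silyl ether alone.

Step 7
Reactants: 9 15-[3,5-dimethoxy-4-(triisopropylsilyloxy)phenyl]-15-oxopentadecanal; 10 1-(triphenylphosphoranylidene)propan-2-one
Product: 11 (E)-1-[3,5-dimethoxy-4-(triisopropylsilyloxy)phenyl]octadec-15-ene-1,17-dione
Conditions: PhMe, 80 °C
Reagents that add atoms: none
Why: The ketone-stabilized Wittig ylide reacts with the aldehyde but not with the aryl ketone and should give the (E)-enone, as stabilized ylides do.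

Step 8
Reactants: 11 (E)-1-[3,5-dimethoxy-4-(triisopropylsilyloxy)phenyl]octadec-15-ene-1,17-dione; 12 dimethyl malonate
Product: 15 5-[14-(4-hydroxy-3,5-dimethoxyphenyl)-14-oxotetradecyl]cyclohexane-1,3-dione, via Dieckmann keto ester 13 (not isolated), via dione carboxylic acid 14 (not isolated)
Conditions: NaOMe, MeOH, reflux; then 2 M aq. NaOH, reflux; then aq. HCl to pH 1, 90 °C
Reagents that add atoms: none
Why: Michael addition of sodiomalonate to the enone and Dieckmann-type closure of the methyl ketone onto one ester give the cyclic keto ester as its stable enolate while methoxide cleaves the aryl silyl ether, and saponification followed by decarboxylation of the vinylogous β-keto acid in hot acid should leave the symmetric dione (the classical dimedone-type annulation).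

Step 9
Reactants: 15 5-[14-(4-hydroxy-3,5-dimethoxyphenyl)-14-oxotetradecyl]cyclohexane-1,3-dione
Product: 16 racemic 3-chloro-5-[14-(4-hydroxy-3,5-dimethoxyphenyl)-14-oxotetradecyl]cyclohex-2-en-1-one
Conditions: (COCl)2 (1.1 equiv), DMF (cat.), CH2Cl2, 0 °C → rt
Reagents that add atoms: oxalyl chloride, O=C(Cl)C(=O)Cl
Why: The enolic dione is a vinylogous carboxylic acid and should be converted by the Vilsmeier-type chloroiminium reagent into the vinylogous acid chloride much faster than the hindered, electron-poor phenol is acylated without base, and the symmetric dione can give only one chloroenone.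

Step 10
Reactants: 16 racemic 3-chloro-5-[14-(4-hydroxy-3,5-dimethoxyphenyl)-14-oxotetradecyl]cyclohex-2-en-1-one
Product: 17 racemic macrocyclic 3-aryloxycyclohex-2-en-1-one (the oxygen at C4 of the 3,5-dimethoxyphenyl ring B is bonded to C3 of the cyclohexenone; C5 of the cyclohexenone carries a (CH2)13 chain that ends at the ketone carbon on C1 of ring B; 22-membered ring)
Conditions: Cs2CO3, dry MeCN, 70 °C, syringe-pump addition of 16 over 12 h, final concentration about 1 mM
Reagents that add atoms: none
Why: Proposed new method: carbonate ionizes the phenol, which the para ketone makes acidic, and the phenoxide oxygen adds to C3 of the chloroenone to give an enolate that expels chloride (vinylogous nucleophilic acyl substitution), so the O–C3 bond and the macrocycle form in one event. The closest known reaction is the intermolecular addition–elimination of phenoxides on 3-chlorocyclohex-2-enones, run here within one molecule under the slow-addition, high-dilution regime used for macrocyclizing nucleophilic aromatic substitutions. The 22-membered ring closes in a 22-exo-trig mode, the attacked C2=C3 bond lying outside the new ring. No stereocentre is created; C5 of the cyclohexenone is already present, stays racemic and is erased in step 12. The step needs ring closure to beat oligomerization and needs bonding at one site only: pseudo-dilution serves the first, and the substrate fixes the second, because the ortho and para carbons of the phenoxide are substituted, the flanking oxygens are methyl ethers, the electrophile is a single chloroenone isomer, and addition of phenoxide to its carbonyl is reversible.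

Step 11
Reactants: 17 racemic macrocyclic 3-aryloxycyclohex-2-en-1-one
Product: 18 racemic 2-bromo derivative of 17 (bromine on C2 of the cyclohexenone, between the carbonyl carbon and the aryloxy carbon)
Conditions: NBS (1.0 equiv), CH2Cl2, 0 °C
Reagents that add atoms: N-bromosuccinimide, O=C1CCC(=O)N1Br
Why: C2 of the vinylogous ester is the most nucleophilic carbon present, so electrophilic bromination should occur there and not on the acyl-deactivated ring B or next to the aryl ketone.

Step 12
Reactants: 18 racemic 2-bromo derivative of 17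
Product: 19 macrocyclic diaryl ether ketone (ring A: benzene with OH on C1, the ether oxygen on C3 and the chain on C5; ring B: 3,5-dimethoxy-4-aryloxyphenyl ketone; (CH2)13 between ring A and the ketone carbon)
Conditions: DBU, MeCN, rt → 50 °C
Reagents that add atoms: none
Why: DBU deconjugates the bromoenone through its dienolate and then removes HBr in a 1,4-sense (hydrogen from C5, bromide from C2) to give a cyclohexa-2,4-dienone that tautomerizes irreversibly to the phenol, the known aromatization of 2-bromo-3-aryloxycyclohexenones.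

Step 13
Reactants: 19 macrocyclic diaryl ether ketone
Product: 20 macrocyclic triphenol ketone (19 with both methoxy groups replaced by hydroxy groups)
Conditions: BBr3, CH2Cl2, −78 °C → rt; then H2O
Reagents that add atoms: none
Why: BBr3 cleaves both aryl methyl ethers by Lewis acid activation and bromide attack on methyl, whereas the diaryl ether has no alkyl carbon to attack and the benzylic carbon is still a ketone, so no benzylic bromide can form.

Step 14
Reactants: 20 macrocyclic triphenol ketone
Product: 21 gravicycle, the (R) benzylic carbinol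
Conditions: RuCl(p-cymene)[(R,R)-TsDPEN] (2 mol %), HCO2H/Et3N (5:2), DMF, 40 °C
Reagents that add atoms: none
Why: Noyori asymmetric transfer hydrogenation delivers hydride through the six-membered metal–ligand bifunctional transition state in which the aryl group is held by a CH–π contact with the p-cymene ligand, so the (R,R)-TsDPEN catalyst should give the (R) carbinol of this aryl alkyl ketone, and the formic acid medium tolerates the free phenols.

Compound list
1 | ω-pentadecalactone (oxacyclohexadecan-2-one) | O=C1CCCCCCCCCCCCCCO1 | starting material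
2 | 15-hydroxy-N-methoxy-N-methylpentadecanamide | CON(C)C(=O)CCCCCCCCCCCCCCO | intermediate
3 | 15-[(tert-butyldimethylsilyl)oxy]-N-methoxy-N-methylpentadecanamide | CON(C)C(=O)CCCCCCCCCCCCCCO[Si](C)(C)C(C)(C)C | intermediate
4 | 4-bromo-2,6-dimethoxyphenol | COc1cc(Br)cc(OC)c1O | starting material
5 | (4-bromo-2,6-dimethoxyphenoxy)triisopropylsilane | COc1cc(Br)cc(OC)c1O[Si](C(C)C)(C(C)C)C(C)C | intermediate
6 | [3,5-dimethoxy-4-(triisopropylsilyloxy)phenyl]lithium | COc1cc([Li])cc(OC)c1O[Si](C(C)C)(C(C)C)C(C)C | intermediate (not isolated)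
7 | 15-[(tert-butyldimethylsilyl)oxy]-1-[3,5-dimethoxy-4-(triisopropylsilyloxy)phenyl]pentadecan-1-one | COc1cc(cc(OC)c1O[Si](C(C)C)(C(C)C)C(C)C)C(=O)CCCCCCCCCCCCCCO[Si](C)(C)C(C)(C)C | intermediate
8 | 1-[3,5-dimethoxy-4-(triisopropylsilyloxy)phenyl]-15-hydroxypentadecan-1-one | COc1cc(cc(OC)c1O[Si](C(C)C)(C(C)C)C(C)C)C(=O)CCCCCCCCCCCCCCO | intermediate
9 | 15-[3,5-dimethoxy-4-(triisopropylsilyloxy)phenyl]-15-oxopentadecanal | COc1cc(cc(OC)c1O[Si](C(C)C)(C(C)C)C(C)C)C(=O)CCCCCCCCCCCCCC=O | intermediate
10 | 1-(triphenylphosphoranylidene)propan-2-one | CC(=O)C=P(c1ccccc1)(c1ccccc1)c1ccccc1 | starting material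
11 | (E)-1-[3,5-dimethoxy-4-(triisopropylsilyloxy)phenyl]octadec-15-ene-1,17-dione | COc1cc(cc(OC)c1O[Si](C(C)C)(C(C)C)C(C)C)C(=O)CCCCCCCCCCCCC/C=C/C(C)=O | intermediate
12 | dimethyl malonate | COC(=O)CC(=O)OC | starting material
13 | methyl 2-[14-(4-hydroxy-3,5-dimethoxyphenyl)-14-oxotetradecyl]-4,6-dioxocyclohexane-1-carboxylate (stereoisomer mixture) | COC(=O)C1C(=O)CC(=O)CC1CCCCCCCCCCCCCC(=O)c1cc(OC)c(O)c(OC)c1 | intermediate (not isolated)
14 | 2-[14-(4-hydroxy-3,5-dimethoxyphenyl)-14-oxotetradecyl]-4,6-dioxocyclohexane-1-carboxylic acid (stereoisomer mixture) | OC(=O)C1C(=O)CC(=O)CC1CCCCCCCCCCCCCC(=O)c1cc(OC)c(O)c(OC)c1 | intermediate (not isolated)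
15 | 5-[14-(4-hydroxy-3,5-dimethoxyphenyl)-14-oxotetradecyl]cyclohexane-1,3-dione | COc1cc(cc(OC)c1O)C(=O)CCCCCCCCCCCCCC1CC(=O)CC(=O)C1 | intermediate
16 | racemic 3-chloro-5-[14-(4-hydroxy-3,5-dimethoxyphenyl)-14-oxotetradecyl]cyclohex-2-en-1-one | COc1cc(cc(OC)c1O)C(=O)CCCCCCCCCCCCCC1CC(Cl)=CC(=O)C1 | intermediate
17 | racemic 22-membered macrocyclic 3-aryloxycyclohex-2-en-1-one (ring B oxygen on C3, chain on C5, aryl ketone para to the ether oxygen) | COc1cc2cc(OC)c1OC1=CC(=O)CC(C1)CCCCCCCCCCCCCC2=O | intermediate
18 | racemic 2-bromo derivative of 17 | COc1cc2cc(OC)c1OC1=C(Br)C(=O)CC(C1)CCCCCCCCCCCCCC2=O | intermediate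
19 | macrocyclic diaryl ether ketone with aromatic ring A (ring A phenol free, ring B as dimethyl ether) | COc1cc2cc(OC)c1Oc1cc(O)cc(c1)CCCCCCCCCCCCCC2=O | intermediate
20 | macrocyclic triphenol ketone | Oc1cc2cc(O)c1Oc1cc(O)cc(c1)CCCCCCCCCCCCCC2=O | intermediate
21 | gravicycle, (R) configuration at the benzylic carbinol | Oc1cc2cc(c1)Oc1c(O)cc(cc1O)[C@H](O)CCCCCCCCCCCCC2 | target

Total step count: 14.
Longest linear sequence: 13 steps (from 1 through steps 1, 2 and 4 to 14).

Steps most likely to fail

1. Step 10. Chain-growth etherification between molecules may outrun closure of the 22-membered ring, or attack by the hindered, acyl-deactivated phenoxide may be slow enough for base to consume the chloroenone. The fallback uses known chemistry: the same phenoxide/chloroenone etherification in its intermolecular form, then ring-closing olefin metathesis. It sets out from 5 and returns at 17.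
 - Ring B piece: aryllithium 6 (from 5) is acylated with N-methoxy-N-methylhex-5-enamide F1 (made from hex-5-enoyl chloride, MeNHOMe·HCl and pyridine) to give 1-[3,5-dimethoxy-4-(triisopropylsilyloxy)phenyl]hex-5-en-1-one F2, and TBAF frees 1-(4-hydroxy-3,5-dimethoxyphenyl)hex-5-en-1-one F3.
 - Ring A piece: undec-10-enal and ylide 10 give (E)-tetradeca-3,13-dien-2-one F4. Malonate 12 under the conditions of step 8 takes it through methyl 2-(dec-9-en-1-yl)-4,6-dioxocyclohexane-1-carboxylate F5 and 2-(dec-9-en-1-yl)-4,6-dioxocyclohexane-1-carboxylic acid F6 to 5-(dec-9-en-1-yl)cyclohexane-1,3-dione F7. Oxalyl chloride with catalytic DMF gives racemic 3-chloro-5-(dec-9-en-1-yl)cyclohex-2-en-1-one F8.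
 - Union and closure: F3 and F8 with K2CO3 in DMF should give 5-(dec-9-en-1-yl)-3-[4-(hex-5-enoyl)-2,6-dimethoxyphenoxy]cyclohex-2-en-1-one F9. Ring-closing metathesis with the second-generation Grubbs catalyst RuCl2(=CHPh)(PCy3)(H2IMes) in dilute CH2Cl2 should give the chain-unsaturated analogue of 17 F10 (C=C between chain carbons 5 and 6 counted from the ketone carbon, E/Z mixture). Diimide (TsNHNH2, NaOAc) should saturate only that isolated alkene and give 17.

2. Step 9. The free phenol may be acylated by oxalyl chloride, or the chloroenone may be hydrolysed during work-up. The fallback masks the phenol before activation; it sets out from 15 and returns at 16.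
 - TBSCl and imidazole in DMF silylate both acidic hydroxyls to 3-[(tert-butyldimethylsilyl)oxy]-5-{14-[4-[(tert-butyldimethylsilyl)oxy]-3,5-dimethoxyphenyl]-14-oxotetradecyl}cyclohex-2-en-1-one F11.
 - Aqueous acetic acid in THF hydrolyses the vinylogous silyl ester only, giving 5-{14-[4-[(tert-butyldimethylsilyl)oxy]-3,5-dimethoxyphenyl]-14-oxotetradecyl}cyclohexane-1,3-dione F12.
 - Oxalyl chloride with catalytic DMF gives racemic 3-chloro-5-{14-[4-[(tert-butyldimethylsilyl)oxy]-3,5-dimethoxyphenyl]-14-oxotetradecyl}cyclohex-2-en-1-one F13.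
 - Et3N·3HF in MeCN removes the aryl silyl ether and gives 16.

3. Step 14. Hydride transfer to the electron-rich ketone may be slow and the facial selectivity insufficient, or the acidic medium may ionize the product carbinol and erode its enantiopurity. The fallback replaces transfer hydrogenation of the free triphenol by oxazaborolidine-catalysed borane reduction of a protected ketone; it sets out from 20 and returns at 21.
 - TBSCl and imidazole give the tris(tert-butyldimethylsilyl) ether of 20 F14.
 - BH3·SMe2 with (S)-2-methyl-CBS-oxazaborolidine should give the (R) carbinol tris(tert-butyldimethylsilyl) ether F15, the aryl group acting as the large substituent.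
 - TBAF removes the three silyl groups and gives 21.

Further compounds
F1 | step 10 | N-methoxy-N-methylhex-5-enamide | C=CCCCC(=O)N(C)OC
F2 | step 10 | 1-[3,5-dimethoxy-4-(triisopropylsilyloxy)phenyl]hex-5-en-1-one | C=CCCCC(=O)c1cc(OC)c(O[Si](C(C)C)(C(C)C)C(C)C)c(OC)c1
F3 | step 10 | 1-(4-hydroxy-3,5-dimethoxyphenyl)hex-5-en-1-one | C=CCCCC(=O)c1cc(OC)c(O)c(OC)c1
F4 | step 10 | (E)-tetradeca-3,13-dien-2-one | CC(=O)/C=C/CCCCCCCCC=C
F5 | step 10 | methyl 2-(dec-9-en-1-yl)-4,6-dioxocyclohexane-1-carboxylate | COC(=O)C1C(=O)CC(=O)CC1CCCCCCCCC=C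
F6 | step 10 | 2-(dec-9-en-1-yl)-4,6-dioxocyclohexane-1-carboxylic acid | OC(=O)C1C(=O)CC(=O)CC1CCCCCCCCC=C
F7 | step 10 | 5-(dec-9-en-1-yl)cyclohexane-1,3-dione | C=CCCCCCCCCC1CC(=O)CC(=O)C1
F8 | step 10 | racemic 3-chloro-5-(dec-9-en-1-yl)cyclohex-2-en-1-one | C=CCCCCCCCCC1CC(Cl)=CC(=O)C1
F9 | step 10 | 5-(dec-9-en-1-yl)-3-[4-(hex-5-enoyl)-2,6-dimethoxyphenoxy]cyclohex-2-en-1-one | C=CCCCC(=O)c1cc(OC)c(OC2=CC(=O)CC(CCCCCCCCC=C)C2)c(OC)c1
F10 | step 10 | chain-unsaturated analogue of 17 (E/Z mixture) | COc1cc2cc(OC)c1OC1=CC(=O)CC(C1)CCCCCCCCC=CCCCC2=O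
F11 | step 9 | 3-[(tert-butyldimethylsilyl)oxy]-5-{14-[4-[(tert-butyldimethylsilyl)oxy]-3,5-dimethoxyphenyl]-14-oxotetradecyl}cyclohex-2-en-1-one | COc1cc(cc(OC)c1O[Si](C)(C)C(C)(C)C)C(=O)CCCCCCCCCCCCCC1CC(=CC(=O)C1)O[Si](C)(C)C(C)(C)C
F12 | step 9 | 5-{14-[4-[(tert-butyldimethylsilyl)oxy]-3,5-dimethoxyphenyl]-14-oxotetradecyl}cyclohexane-1,3-dione | COc1cc(cc(OC)c1O[Si](C)(C)C(C)(C)C)C(=O)CCCCCCCCCCCCCC1CC(=O)CC(=O)C1
F13 | step 9 | racemic 3-chloro-5-{14-[4-[(tert-butyldimethylsilyl)oxy]-3,5-dimethoxyphenyl]-14-oxotetradecyl}cyclohex-2-en-1-one | COc1cc(cc(OC)c1O[Si](C)(C)C(C)(C)C)C(=O)CCCCCCCCCCCCCC1CC(Cl)=CC(=O)C1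
F14 | step 14 | tris(tert-butyldimethylsilyl) ether of 20 | CC(C)(C)[Si](C)(C)Oc1cc2cc(O[Si](C)(C)C(C)(C)C)c1Oc1cc(O[Si](C)(C)C(C)(C)C)cc(c1)CCCCCCCCCCCCCC2=O
F15 | step 14 | (R) carbinol tris(tert-butyldimethylsilyl) ether | CC(C)(C)[Si](C)(C)Oc1cc2cc(c1)Oc1c(O[Si](C)(C)C(C)(C)C)cc(cc1O[Si](C)(C)C(C)(C)C)[C@H](O)CCCCCCCCCCCCC2
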